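**Retrosynthetic overview**
1. The quinone methide (ring E) comes from acid-triggered loss of three MOM groups and water from a triaryl carbinol. The carbinol comes from 4-(methoxymethoxy)phenyllithium and a hindered benzophenone, which traces back through PhMgBr and a benzaldehyde to a benzoate ester.
2. The diaryl alkyne comes from Sonogashira coupling of the salicylate-derived aryl triflate with 1-ethynyl-4-(methoxymethoxy)benzene.
3. The ring A salicylate comes from DDQ aromatisation of a cyclohexenone made by intramolecular aldol condensation. Its precursor comes from the key intermolecular Michael addition of ethyl 3-oxopentanoate to 4-methoxycinnamaldehyde, which joins the ester-bearing carbon to the aryl-bearing carbon of ring A.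
4. Ring order: only ring A is built (steps 1–3). Rings B (biaryl phenol), C (alkynyl phenol), D (phenyl) and E (future dienone) are bought as benzene rings and attached in the order B, C, D, E.

**Assumption:** the SMILES has no stereocentre, no stereodefined double bond (the dienone end of the exocyclic C=C is symmetrical) and no axial descriptor. The target is therefore made as drawn, without an enantioselective step. The transient stereocentres in 3–5, 19, 22 and 23 are all destroyed later.

**Step 1**
Reactants: 1 ethyl 3-oxopentanoate; 2 (E)-3-(4-methoxyphenyl)prop-2-enal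
Product: 3 ethyl 3-(4-methoxyphenyl)-5-oxo-2-propanoylpentanoate (stereoisomer mixture)
Conditions: 2-[diphenyl(trimethylsilyloxy)methyl]pyrrolidine (either enantiomer or racemate, 10 mol%), PhCO2H (10 mol%), EtOH, rt, 24–48 h
Reagents that add atoms: none
Why: This is an intermolecular Michael addition under iminium catalysis, in which the bulky amine shields the C=N carbon so the soft β-keto ester enol adds 1,4 rather than 1,2 (Knoevenagel); the two new stereocentres form as a mixture and are erased in step 3.

**Step 2**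
Reactants: 3 ethyl 3-(4-methoxyphenyl)-5-oxo-2-propanoylpentanoate
Product: 5 ethyl 6-(4-methoxyphenyl)-3-methyl-2-oxocyclohex-3-ene-1-carboxylate (stereoisomer mixture), via ketol 4 (not isolated)
Conditions: NaOEt (0.2 equiv), EtOH, 0 °C to rt; then p-TsOH·H2O (0.4 equiv), toluene, reflux, Dean–Stark
Reagents that add atoms: none
Why: This is an intramolecular aldol condensation (the ring-closing half of a Robinson-type annulation), in which only the CH2 of the propanoyl group can reach the aldehyde through a six-membered transition state and acid then dehydrates the ketol to the conjugated enone; all stereocentres are transient.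

**Step 3**
Reactants: 5 ethyl 6-(4-methoxyphenyl)-3-methyl-2-oxocyclohex-3-ene-1-carboxylate
Product: 6 ethyl 2-hydroxy-6-(4-methoxyphenyl)-3-methylbenzoate
Conditions: DDQ (1.2 equiv), toluene, 80 °C
Reagents that add atoms: none
Why: This is an oxidative aromatisation, in which DDQ takes the allylic and p-anisyl-benzylic hydride from the dienol tautomer and proton loss with tautomerisation gives the hydrogen-bonded salicylate, deleting both stereocentres.

**Step 4**
Reactants: 6 ethyl 2-hydroxy-6-(4-methoxyphenyl)-3-methylbenzoate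
Product: 7 ethyl 6-(4-methoxyphenyl)-3-methyl-2-(trifluoromethylsulfonyloxy)benzoate
Conditions: Tf2O (1.3 equiv), pyridine (3 equiv), CH2Cl2, 0 °C to rt
Reagents that add atoms: trifluoromethanesulfonic anhydride, O=S(=O)(OS(=O)(=O)C(F)(F)F)C(F)(F)F
Why: This is an O-sulfonylation of the only free phenol, and the very electrophilic anhydride overcomes the hydrogen bond and the two ortho groups.

**Step 5**
Reactants: 7 ethyl 6-(4-methoxyphenyl)-3-methyl-2-(trifluoromethylsulfonyloxy)benzoate
Product: 8 ethyl 6-(4-hydroxyphenyl)-3-methyl-2-(trifluoromethylsulfonyloxy)benzoate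
Conditions: BBr3 (2.5 equiv), CH2Cl2, −78 to 0 °C; then ice-water
Reagents that add atoms: none
Why: This is a Lewis-acid aryl methyl ether cleavage done before the alkyne and carbinol exist; the aryl triflate is inert to BBr3 and the twisted, hindered ethyl ester is cleaved much more slowly than the anisole at or below 0 °C.

**Step 6**
Reactants: 8 ethyl 6-(4-hydroxyphenyl)-3-methyl-2-(trifluoromethylsulfonyloxy)benzoate
Product: 9 ethyl 6-[4-(methoxymethoxy)phenyl]-3-methyl-2-(trifluoromethylsulfonyloxy)benzoate
Conditions: MOMCl (1.5 equiv), i-Pr2NEt (2 equiv), CH2Cl2, 0 °C to rt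
Reagents that add atoms: chloromethyl methyl ether, COCCl
Why: This is an O-alkylation (MOM protection) of the single unhindered phenol, giving an acetal that withstands every basic, hydridic and organometallic step ahead and falls off in dilute acid at the end.

**Step 7**
Reactants: 10 4-iodophenol
Product: 11 1-iodo-4-(methoxymethoxy)benzene
Conditions: MOMCl (1.3 equiv), i-Pr2NEt (1.8 equiv), CH2Cl2, 0 °C to rt
Reagents that add atoms: chloromethyl methyl ether, COCCl
Why: This is a MOM protection of a simple phenol, and the product serves as the common precursor of rings C and E.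

**Step 8**
Reactants: 11 1-iodo-4-(methoxymethoxy)benzene; 12 ethynyltrimethylsilane
Product: 13 {[4-(methoxymethoxy)phenyl]ethynyl}trimethylsilane
Conditions: PdCl2(PPh3)2 (2 mol%), CuI (4 mol%), Et3N, THF, rt
Reagents that add atoms: none
Why: This is a Sonogashira coupling of an unhindered aryl iodide, which runs at room temperature while the silyl cap blocks double coupling.

**Step 9**
Reactants: 13 {[4-(methoxymethoxy)phenyl]ethynyl}trimethylsilane
Product: 14 1-ethynyl-4-(methoxymethoxy)benzene
Conditions: K2CO3 (0.2 equiv), MeOH, rt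
Reagents that add atoms: none
Why: This is a methoxide-catalysed protodesilylation of an alkynylsilane, to which the MOM acetal is inert.

**Step 10**
Reactants: 9 ethyl 6-[4-(methoxymethoxy)phenyl]-3-methyl-2-(trifluoromethylsulfonyloxy)benzoate; 14 1-ethynyl-4-(methoxymethoxy)benzene
Product: 15 ethyl 6-[4-(methoxymethoxy)phenyl]-2-{[4-(methoxymethoxy)phenyl]ethynyl}-3-methylbenzoate
Conditions: PdCl2(PPh3)2 (5 mol%), CuI (10 mol%), Et3N (5 equiv), degassed DMF, 80 °C, slow addition of 14 (1.5 equiv)
Reagents that add atoms: none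
Why: This is a Sonogashira coupling in which the ortho ester speeds oxidative addition of zerovalent palladium into the C–OTf bond and the rod-shaped copper acetylide is small enough for the di-ortho-substituted site.

**Step 11**
Reactants: 15 ethyl 6-[4-(methoxymethoxy)phenyl]-2-{[4-(methoxymethoxy)phenyl]ethynyl}-3-methylbenzoate
Product: 16 (6-[4-(methoxymethoxy)phenyl]-2-{[4-(methoxymethoxy)phenyl]ethynyl}-3-methylphenyl)methanol
Conditions: i-Bu2AlH (3 equiv), CH2Cl2, −78 to 0 °C; aq potassium sodium tartrate
Reagents that add atoms: none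
Why: This is an ester reduction by an electrophilic hydride that first binds the carbonyl oxygen and so copes with the flanking groups, while the diaryl alkyne and MOM acetals are untouched at or below 0 °C.

**Step 12**
Reactants: 16 (6-[4-(methoxymethoxy)phenyl]-2-{[4-(methoxymethoxy)phenyl]ethynyl}-3-methylphenyl)methanol
Product: 17 6-[4-(methoxymethoxy)phenyl]-2-{[4-(methoxymethoxy)phenyl]ethynyl}-3-methylbenzaldehyde
Conditions: Dess–Martin periodinane (1.3 equiv), CH2Cl2, rt
Reagents that add atoms: none
Why: This is a Dess–Martin oxidation of a primary benzylic alcohol, which stops cleanly at the aldehyde under near-neutral conditions.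

**Step 13**
Reactants: 17 6-[4-(methoxymethoxy)phenyl]-2-{[4-(methoxymethoxy)phenyl]ethynyl}-3-methylbenzaldehyde; 18 phenylmagnesium bromide
Product: 19 (6-[4-(methoxymethoxy)phenyl]-2-{[4-(methoxymethoxy)phenyl]ethynyl}-3-methylphenyl)(phenyl)methanol (racemic)
Conditions: PhMgBr (1.5 equiv), THF, 0 °C; aq NH4Cl
Reagents that add atoms: none
Why: This is a Grignard 1,2-addition to a non-enolisable aldehyde, and the new stereocentre is racemic and is removed in step 14.

**Step 14**
Reactants: 19 (6-[4-(methoxymethoxy)phenyl]-2-{[4-(methoxymethoxy)phenyl]ethynyl}-3-methylphenyl)(phenyl)methanol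
Product: 20 (6-[4-(methoxymethoxy)phenyl]-2-{[4-(methoxymethoxy)phenyl]ethynyl}-3-methylphenyl)(phenyl)methanone
Conditions: Dess–Martin periodinane (1.5 equiv), CH2Cl2, rt
Reagents that add atoms: none
Why: This is a Dess–Martin oxidation of a doubly benzylic secondary alcohol to the benzophenone, with no over-oxidation possible.

**Step 15**
Reactants: 20 (6-[4-(methoxymethoxy)phenyl]-2-{[4-(methoxymethoxy)phenyl]ethynyl}-3-methylphenyl)(phenyl)methanone; 11 1-iodo-4-(methoxymethoxy)benzene
Product: 22 (6-[4-(methoxymethoxy)phenyl]-2-{[4-(methoxymethoxy)phenyl]ethynyl}-3-methylphenyl)[4-(methoxymethoxy)phenyl](phenyl)methanol (racemic), via 4-(methoxymethoxy)phenyllithium 21 (not isolated)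
Conditions: 11 (2.2 equiv), n-BuLi (2.0 equiv), THF, −78 °C, 30 min; then 20, −78 to 0 °C; aq NH4Cl
Reagents that add atoms: none
Why: This is an iodine–lithium exchange followed by aryllithium 1,2-addition to a non-enolisable ketone whose twisted carbonyl is open on the side of the slim alkyne; the new stereocentre is racemic and vanishes in step 16.

**Step 16**
Reactants: 22 (6-[4-(methoxymethoxy)phenyl]-2-{[4-(methoxymethoxy)phenyl]ethynyl}-3-methylphenyl)[4-(methoxymethoxy)phenyl](phenyl)methanol
Product: 24 selaginellin A, via triphenol carbinol 23 (not isolated)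
Conditions: 3 M aq HCl/THF (1:4), 40 °C; aq NaHCO3 work-up; then toluene azeotrope, 60 °C
Reagents that add atoms: none
Why: This is an acetal hydrolysis of the three MOM ethers followed by acid-catalysed 1,6-elimination of water from the 4-hydroxytrityl alcohol (fuchsone formation), driven by conjugation and by relief of strain at the crowded sp3 carbon, which ceases to be a stereocentre.

**Compound list**
1 | ethyl 3-oxopentanoate | CCC(=O)CC(=O)OCC | starting material
2 | (E)-3-(4-methoxyphenyl)prop-2-enal | COc1ccc(/C=C/C=O)cc1 | starting material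
3 | ethyl 3-(4-methoxyphenyl)-5-oxo-2-propanoylpentanoate (stereoisomer mixture) | CCOC(=O)C(C(=O)CC)C(CC=O)c1ccc(OC)cc1 | intermediate
4 | ethyl 4-hydroxy-6-(4-methoxyphenyl)-3-methyl-2-oxocyclohexane-1-carboxylate (ketol, stereoisomer mixture, not isolated) | CCOC(=O)C1C(=O)C(C)C(O)CC1c1ccc(OC)cc1 | intermediate
5 | ethyl 6-(4-methoxyphenyl)-3-methyl-2-oxocyclohex-3-ene-1-carboxylate (stereoisomer mixture) | CCOC(=O)C1C(=O)C(C)=CCC1c1ccc(OC)cc1 | intermediate
6 | ethyl 2-hydroxy-6-(4-methoxyphenyl)-3-methylbenzoate | CCOC(=O)c1c(O)c(C)ccc1-c1ccc(OC)cc1 | intermediate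
7 | ethyl 6-(4-methoxyphenyl)-3-methyl-2-(trifluoromethylsulfonyloxy)benzoate | CCOC(=O)c1c(OS(=O)(=O)C(F)(F)F)c(C)ccc1-c1ccc(OC)cc1 | intermediate
8 | ethyl 6-(4-hydroxyphenyl)-3-methyl-2-(trifluoromethylsulfonyloxy)benzoate | CCOC(=O)c1c(OS(=O)(=O)C(F)(F)F)c(C)ccc1-c1ccc(O)cc1 | intermediate
9 | ethyl 6-[4-(methoxymethoxy)phenyl]-3-methyl-2-(trifluoromethylsulfonyloxy)benzoate | CCOC(=O)c1c(OS(=O)(=O)C(F)(F)F)c(C)ccc1-c1ccc(OCOC)cc1 | intermediate
10 | 4-iodophenol | Oc1ccc(I)cc1 | starting material
11 | 1-iodo-4-(methoxymethoxy)benzene | COCOc1ccc(I)cc1 | intermediate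
12 | ethynyltrimethylsilane | C#C[Si](C)(C)C | starting material
13 | {[4-(methoxymethoxy)phenyl]ethynyl}trimethylsilane | COCOc1ccc(C#C[Si](C)(C)C)cc1 | intermediate
14 | 1-ethynyl-4-(methoxymethoxy)benzene | COCOc1ccc(C#C)cc1 | intermediate
15 | ethyl 6-[4-(methoxymethoxy)phenyl]-2-{[4-(methoxymethoxy)phenyl]ethynyl}-3-methylbenzoate | CCOC(=O)c1c(C#Cc2ccc(OCOC)cc2)c(C)ccc1-c1ccc(OCOC)cc1 | intermediate
16 | (6-[4-(methoxymethoxy)phenyl]-2-{[4-(methoxymethoxy)phenyl]ethynyl}-3-methylphenyl)methanol | OCc1c(C#Cc2ccc(OCOC)cc2)c(C)ccc1-c1ccc(OCOC)cc1 | intermediate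
17 | 6-[4-(methoxymethoxy)phenyl]-2-{[4-(methoxymethoxy)phenyl]ethynyl}-3-methylbenzaldehyde | O=Cc1c(C#Cc2ccc(OCOC)cc2)c(C)ccc1-c1ccc(OCOC)cc1 | intermediate
18 | phenylmagnesium bromide | Br[Mg]c1ccccc1 | starting material
19 | (6-[4-(methoxymethoxy)phenyl]-2-{[4-(methoxymethoxy)phenyl]ethynyl}-3-methylphenyl)(phenyl)methanol (racemic) | OC(c1ccccc1)c1c(C#Cc2ccc(OCOC)cc2)c(C)ccc1-c1ccc(OCOC)cc1 | intermediate
20 | (6-[4-(methoxymethoxy)phenyl]-2-{[4-(methoxymethoxy)phenyl]ethynyl}-3-methylphenyl)(phenyl)methanone | O=C(c1ccccc1)c1c(C#Cc2ccc(OCOC)cc2)c(C)ccc1-c1ccc(OCOC)cc1 | intermediate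
21 | 4-(methoxymethoxy)phenyllithium (not isolated) | [Li]c1ccc(OCOC)cc1 | intermediate
22 | (6-[4-(methoxymethoxy)phenyl]-2-{[4-(methoxymethoxy)phenyl]ethynyl}-3-methylphenyl)[4-(methoxymethoxy)phenyl](phenyl)methanol (racemic) | OC(c1ccccc1)(c1ccc(OCOC)cc1)c1c(C#Cc2ccc(OCOC)cc2)c(C)ccc1-c1ccc(OCOC)cc1 | intermediate
23 | {6-(4-hydroxyphenyl)-2-[(4-hydroxyphenyl)ethynyl]-3-methylphenyl}(4-hydroxyphenyl)(phenyl)methanol (triphenol carbinol, racemic, not isolated) | OC(c1ccccc1)(c1ccc(O)cc1)c1c(C#Cc2ccc(O)cc2)c(C)ccc1-c1ccc(O)cc1 | intermediate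
24 | selaginellin A, 4-[{6-(4-hydroxyphenyl)-2-[(4-hydroxyphenyl)ethynyl]-3-methylphenyl}(phenyl)methylidene]cyclohexa-2,5-dien-1-one | Cc1ccc(-c2ccc(O)cc2)c(C(=C2C=CC(=O)C=C2)c2ccccc2)c1C#Cc1ccc(O)cc1 | target

**Total step count:** 16.
**Longest linear sequence:** 13 steps (steps 1–6 and 10–16). Steps 7–9 form a three-step side branch.

**Steps most likely to fail**

**Step 1.** The electron-rich enal may react slowly, or Knoevenagel 1,2-addition may compete. The fallback sets out from 1 and comes back at 6, bypassing 3–5, by a Chan-type formal [3+3] cyclocondensation based on Mukaiyama aldol reactivity.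
- Compound 1 is silylated with Me3SiCl/Et3N to ethyl 3-(trimethylsilyloxy)pent-2-enoate F1.
- LDA and then Me3SiCl in THF at −78 °C convert this to 1-ethoxy-1,3-bis(trimethylsilyloxy)penta-1,3-diene F2.
- Purchased 4'-methoxyacetophenone is treated with HC(OMe)3, BF3·OEt2 and i-Pr2NEt in CH2Cl2 to give 3,3-dimethoxy-1-(4-methoxyphenyl)propan-1-one F3.
- TiCl4 in CH2Cl2 (−78 °C to rt) bonds the methyl-bearing terminus of the diene to the more reactive acetal carbon. The central nucleophilic carbon then closes onto the aryl ketone, and eliminations aromatise the ring directly to 6 with the same substitution pattern.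

**Step 10.** The di-ortho-substituted triflate may couple slowly, with alkyne homocoupling or triflate hydrolysis taking over. The fallback sets out from 14 and 9 and comes back at 15, replacing the copper acetylide by a tin nucleophile.
- Compound 14 is stannylated with Bu3SnOMe and ZnBr2 (5 mol%) in THF to tributyl{[4-(methoxymethoxy)phenyl]ethynyl}stannane F4.
- A Stille coupling with 9 follows, using Pd(PPh3)4 (5 mol%) and LiCl (3 equiv) in 1,4-dioxane at 100 °C. Chloride turns the cationic arylpalladium triflate into a neutral chloride complex that transmetalates cleanly. No oxidisable acetylide and no amine are present.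

**Step 15.** The hindered ketone may react sluggishly. The fallback sets out from 17 and comes back at 22, reversing the order in which rings D and E are attached so that the smallest and most reactive aryl nucleophile makes the quaternary carbon.
- Aryllithium 21, made as in step 15, is added to aldehyde 17 at −78 °C. This gives (6-[4-(methoxymethoxy)phenyl]-2-{[4-(methoxymethoxy)phenyl]ethynyl}-3-methylphenyl)[4-(methoxymethoxy)phenyl]methanol F5.
- Dess–Martin periodinane oxidises it to (6-[4-(methoxymethoxy)phenyl]-2-{[4-(methoxymethoxy)phenyl]ethynyl}-3-methylphenyl)[4-(methoxymethoxy)phenyl]methanone F6.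
- Commercial PhLi in THF (−78 to 0 °C) then delivers 22.

**Further compounds**
F1 | step 1 | ethyl 3-(trimethylsilyloxy)pent-2-enoate (E/Z mixture) | CCC(O[Si](C)(C)C)=CC(=O)OCC
F2 | step 1 | 1-ethoxy-1,3-bis(trimethylsilyloxy)penta-1,3-diene (isomer mixture) | CC=C(O[Si](C)(C)C)C=C(OCC)O[Si](C)(C)C
F3 | step 1 | 3,3-dimethoxy-1-(4-methoxyphenyl)propan-1-one | COc1ccc(C(=O)CC(OC)OC)cc1
F4 | step 10 | tributyl{[4-(methoxymethoxy)phenyl]ethynyl}stannane | CCCC[Sn](CCCC)(CCCC)C#Cc1ccc(OCOC)cc1
F5 | step 15 | (6-[4-(methoxymethoxy)phenyl]-2-{[4-(methoxymethoxy)phenyl]ethynyl}-3-methylphenyl)[4-(methoxymethoxy)phenyl]methanol (racemic) | OC(c1ccc(OCOC)cc1)c1c(C#Cc2ccc(OCOC)cc2)c(C)ccc1-c1ccc(OCOC)cc1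
F6 | step 15 | (6-[4-(methoxymethoxy)phenyl]-2-{[4-(methoxymethoxy)phenyl]ethynyl}-3-methylphenyl)[4-(methoxymethoxy)phenyl]methanone | O=C(c1ccc(OCOC)cc1)c1c(C#Cc2ccc(OCOC)cc2)c(C)ccc1-c1ccc(OCOC)cc1
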